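**Retrosynthetic overview**

1. Target 22 ⇐ 21 ⇐ 20 by desilylation and hydrogenolysis; 20 ⇐ 1,4-diol 18 ⇐ lactol 17 by cyclodehydration and borohydride reduction.
2. Feature used: in the tetrahydrofuran (O1, C2–C5), C2 is a bare O–CH2 on C3, and in the ring-opened styrene 13 (C3=C7') C3 is homoallylic to the C5 hydroxyl. C2 is therefore disconnected as carbon monoxide (bonds C2–C3 and O1–C2): 17 ⇐ 13 + CO 14.
3. 13 ⇐ 12 ⇐ 11: C4 and C7 come from one auxiliary-controlled boron syn-aldol (bond C4–C7) of imide 7 with aldehyde 9.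
4. 7 ⇐ acid 4 + oxazolidinone 5; 4 ⇐ bromide 2 + but-3-enoic acid 3 (Heck); 2 ⇐ 1; 9 ⇐ 8.
5. Ring order: the tetrahydrofuran is the only ring made. It is closed as the lactol in step 8, opened by reduction in step 9 and closed again as the ether in step 10.

Key step: step 8

Remark: the numbering used is O1, C2–C5 for the tetrahydrofuran; C3 carries the guaiacylmethyl carbon C7' and C4 carries the carbinol carbon C7. In this numbering the target is (3R,4R,7S) with the 3,4-substituents trans. Lactol 17 is taken as an anomeric mixture at C2, which does not matter because C2 ends as CH2.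

**Route**

Step 1
Reactants: 1 4-bromo-2-methoxyphenol
Product: 2 1-(benzyloxy)-4-bromo-2-methoxybenzene
Conditions: BnBr, K2CO3, DMF, rt
Reagents that add atoms: benzyl bromide, BrCc1ccccc1
Why: Williamson ether synthesis; the phenoxide is alkylated by the primary benzylic bromide and the aryl bromide is inert.

Step 2
Reactants: 2 1-(benzyloxy)-4-bromo-2-methoxybenzene, 3 but-3-enoic acid
Product: 4 (E)-4-[4-(benzyloxy)-3-methoxyphenyl]but-3-enoic acid
Conditions: Pd(OAc)2 (cat.), P(o-tol)3, Et3N, MeCN, 85 °C; then aq. HCl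
Reagents that add atoms: none
Why: Mizoroki–Heck reaction; the aryl group adds to the terminal alkene carbon and β-hydride elimination from the new benzylic CH2 should give the aryl-conjugated (E)-alkene, leaving the acid β,γ-unsaturated.

Step 3
Reactants: 4 (E)-4-[4-(benzyloxy)-3-methoxyphenyl]but-3-enoic acid, 5 (S)-4-benzyloxazolidin-2-one
Product: 7 (S)-4-benzyl-3-[(E)-4-(4-benzyloxy-3-methoxyphenyl)but-3-enoyl]oxazolidin-2-one, via mixed pivalic anhydride 6 (not isolated)
Conditions: PivCl, Et3N, THF, −20 °C; then 5, LiCl, −20 °C → rt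
Reagents that add atoms: none
Why: N-acylation of an oxazolidinone through a mixed anhydride; LiCl/Et3N acylates the carbamate nitrogen without strong base, so the β,γ-alkene should not move into conjugation.

Step 4
Reactants: 8 syringaldehyde
Product: 9 4-(benzyloxy)-3,5-dimethoxybenzaldehyde
Conditions: BnBr, K2CO3, DMF, 60 °C
Reagents that add atoms: benzyl bromide, BrCc1ccccc1
Why: Williamson ether synthesis on the hindered phenoxide; the aldehyde is not enolisable and is untouched.

Step 5
Reactants: 7 (S)-4-benzyl-3-[(E)-4-(4-benzyloxy-3-methoxyphenyl)but-3-enoyl]oxazolidin-2-one, 9 4-(benzyloxy)-3,5-dimethoxybenzaldehyde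
Product: 11 (S)-4-benzyl-3-[(S,E)-2-[(S)-(4-benzyloxy-3,5-dimethoxyphenyl)(hydroxy)methyl]-4-(4-benzyloxy-3-methoxyphenyl)but-3-enoyl]oxazolidin-2-one, via boron dienolate 10 (not isolated)
Conditions: Bu2BOTf, iPr2NEt, CH2Cl2, −78 → 0 °C; 9, −78 → 0 °C; then pH 7 buffer, MeOH, H2O2, 0 °C
Reagents that add atoms: none
Why: Evans boron syn-aldol reaction; the (Z)-dienolate 10 reacts at its α-carbon through a Zimmerman–Traxler chair on the face turned away from the benzyl group of the auxiliary, which sets C4 and C7 together as the (S,S) syn pair that maps onto (4R,7S) of the target.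

Step 6
Reactants: 11 the syn-aldol adduct
Product: 12 (S)-4-benzyl-3-[(S,E)-2-[(S)-(4-benzyloxy-3,5-dimethoxyphenyl)(tert-butyldimethylsilyloxy)methyl]-4-(4-benzyloxy-3-methoxyphenyl)but-3-enoyl]oxazolidin-2-one
Conditions: TBSOTf, 2,6-lutidine, CH2Cl2, −78 → 0 °C
Reagents that add atoms: tert-butyldimethylsilyl triflate, CC(C)(C)[Si](C)(C)OS(=O)(=O)C(F)(F)F
Why: Silylation of the secondary benzylic alcohol under non-nucleophilic base; it blocks retro-aldol cleavage and later leaves the C5 hydroxyl as the only free OH.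

Step 7
Reactants: 12 the silylated aldol adduct
Product: 13 (R,E)-2-[(S)-(4-benzyloxy-3,5-dimethoxyphenyl)(tert-butyldimethylsilyloxy)methyl]-4-(4-benzyloxy-3-methoxyphenyl)but-3-en-1-ol
Conditions: LiBH4, MeOH (1 equiv), THF, 0 °C
Reagents that add atoms: none
Why: Reductive cleavage of the N-acyl oxazolidinone by LiBH4 gives the primary C5 alcohol and returns the auxiliary; hydride attack is faster than enolisation, so C4 is kept (its descriptor changes from S to R only through the CIP priorities).

Step 8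
Reactants: 13 (R,E)-2-[(S)-(4-benzyloxy-3,5-dimethoxyphenyl)(tert-butyldimethylsilyloxy)methyl]-4-(4-benzyloxy-3-methoxyphenyl)but-3-en-1-ol, 14 carbon monoxide
Product: 17 (3R,4R)-3-(4-benzyloxy-3-methoxybenzyl)-4-[(S)-(4-benzyloxy-3,5-dimethoxyphenyl)(tert-butyldimethylsilyloxy)methyl]tetrahydrofuran-2-ol (anomeric mixture), via substrate phosphinite 15 (not isolated), via hydroxy aldehyde 16 (not isolated)
Conditions: Rh(acac)(CO)2 (2 mol%), Ph2POMe (20 mol%), 4 Å MS, CO/H2 (1:1, 20 bar), THF, 45 °C; then vent, DBU (0.2 equiv), rt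
Reagents that add atoms: none
Why: Proposed new method: methyl diphenylphosphinite exchanges reversibly onto the only free hydroxyl (on C5) to give phosphinite 15, whose phosphorus holds Rh–H so that syn hydrometalation of C3=C7' runs through a six-membered Rh–P–O–C5–C4–C3 chelate (Rh to C3, H to C7'), and CO insertion, hydrogenolysis and ligand exchange then release aldehyde 16. The closest known reaction type is the Rh-catalysed hydroformylation of homoallylic alcohols directed by catalytic, reversibly bound phosphinite ligands, which gives γ-lactols from terminal and alkyl-substituted 1,2-disubstituted alkenes; an aryl-conjugated alkene is the untested extension. The tetrahydrofuran ring closes by 5-exo-trig addition of the C5 hydroxyl to the formyl carbon C2 (bond O1–C2), giving the lactol as an anomeric mixture. C3 is controlled twice: kinetically by the chair-like chelate, in which the C4 substituent lies pseudo-equatorial and the 3,4-trans arrangement results, and thermodynamically because C3 is α to the masked aldehyde, so DBU should equilibrate any cis isomer through open-chain 16 to the more stable 3,4-trans lactol. The step needs the formyl group on C3 against the preference of a styrene for the benzylic carbon C7' (η3-benzyl rhodium); the tether secures this, since only Rh on C3 closes the six-membered chelate, and the excess of ligand over Rh together with the mild temperature keeps the undirected pathway slow. The silyl ether on O7 leaves a single hydroxyl to bind the ligand and to cyclise, and the CO pressure makes insertion faster than β-hydride elimination toward C4, so that C4 should not be scrambled.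

Step 9
Reactants: 17 the 3,4-trans lactol
Product: 18 (2R,3R)-2-(4-benzyloxy-3-methoxybenzyl)-3-[(S)-(4-benzyloxy-3,5-dimethoxyphenyl)(tert-butyldimethylsilyloxy)methyl]butane-1,4-diol
Conditions: NaBH4, MeOH/THF, 0 °C
Reagents that add atoms: none
Why: Borohydride reduction of the lactol through its open-chain aldehyde; reduction is faster than enolisation, so C3 is kept, and this mild hydride is chosen over an acidic silane reduction to spare the ionisable benzylic silyl ether.

Step 10
Reactants: 18 the 1,4-diol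
Product: 20 (3R,4R)-3-(4-benzyloxy-3-methoxybenzyl)-4-[(S)-(4-benzyloxy-3,5-dimethoxyphenyl)(tert-butyldimethylsilyloxy)methyl]tetrahydrofuran, via alkoxyphosphonium salt 19 (not isolated)
Conditions: PPh3, DIAD, THF, 0 °C → rt
Reagents that add atoms: none
Why: Mitsunobu cyclodehydration of a 1,4-diol; one primary hydroxyl is activated as the alkoxyphosphonium ion and displaced by the other in a 5-exo-tet closure, and since both carbinol carbons are CH2 either activation gives the same ring and no stereocentre is touched.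

Step 11
Reactants: 20 the protected tetrahydrofuran
Product: 21 4-{[(3R,4R)-4-[(S)-(tert-butyldimethylsilyloxy)(4-hydroxy-3,5-dimethoxyphenyl)methyl]tetrahydrofuran-3-yl]methyl}-2-methoxyphenol
Conditions: H2 (1 atm), 10% Pd/C, EtOAc, rt
Reagents that add atoms: none
Why: Hydrogenolysis of the two aryl benzyl ethers; the benzylic C7–O bond is still a bulky silyl ether and should resist cleavage in a neutral solvent.

Step 12
Reactants: 21 the bis-phenol silyl ether
Product: 22 (S)-(4-hydroxy-3,5-dimethoxyphenyl)[(3R,4R)-4-(4-hydroxy-3-methoxybenzyl)tetrahydrofuran-3-yl]methanol (target, CNP0307127.1)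
Conditions: TBAF, AcOH (1:1), THF, 0 °C → rt
Reagents that add atoms: none
Why: Fluoride desilylation; buffering with acetic acid keeps the phenols protonated, so the p-hydroxybenzylic C7 centre should neither epimerise nor eliminate through a quinone methide.

**Compound list**

1 | 4-bromo-2-methoxyphenol | COc1cc(Br)ccc1O | starting material
2 | 1-(benzyloxy)-4-bromo-2-methoxybenzene | COc1cc(Br)ccc1OCc1ccccc1 | intermediate
3 | but-3-enoic acid | C=CCC(=O)O | starting material
4 | (E)-4-[4-(benzyloxy)-3-methoxyphenyl]but-3-enoic acid | COc1cc(/C=C/CC(=O)O)ccc1OCc1ccccc1 | intermediate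
5 | (S)-4-benzyloxazolidin-2-one | O=C1N[C@@H](Cc2ccccc2)CO1 | starting material
6 | (E)-4-[4-(benzyloxy)-3-methoxyphenyl]but-3-enoic pivalic anhydride | COc1cc(/C=C/CC(=O)OC(=O)C(C)(C)C)ccc1OCc1ccccc1 | intermediate (not isolated)
7 | (S)-4-benzyl-3-[(E)-4-(4-benzyloxy-3-methoxyphenyl)but-3-enoyl]oxazolidin-2-one | COc1cc(/C=C/CC(=O)N2C(=O)OC[C@@H]2Cc2ccccc2)ccc1OCc1ccccc1 | intermediate
8 | syringaldehyde (4-hydroxy-3,5-dimethoxybenzaldehyde) | COc1cc(C=O)cc(OC)c1O | starting material
9 | 4-(benzyloxy)-3,5-dimethoxybenzaldehyde | COc1cc(C=O)cc(OC)c1OCc1ccccc1 | intermediate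
10 | dibutylboron (Z)-dienolate of imide 7 | COc1cc(/C=C/C=C(\OB(CCCC)CCCC)N2C(=O)OC[C@@H]2Cc2ccccc2)ccc1OCc1ccccc1 | intermediate (not isolated)
11 | (S)-4-benzyl-3-[(S,E)-2-[(S)-(4-benzyloxy-3,5-dimethoxyphenyl)(hydroxy)methyl]-4-(4-benzyloxy-3-methoxyphenyl)but-3-enoyl]oxazolidin-2-one | COc1cc(/C=C/[C@H](C(=O)N2C(=O)OC[C@@H]2Cc2ccccc2)[C@H](O)c2cc(OC)c(OCc3ccccc3)c(OC)c2)ccc1OCc1ccccc1 | intermediate
12 | tert-butyldimethylsilyl ether of 11 | COc1cc(/C=C/[C@H](C(=O)N2C(=O)OC[C@@H]2Cc2ccccc2)[C@H](O[Si](C)(C)C(C)(C)C)c2cc(OC)c(OCc3ccccc3)c(OC)c2)ccc1OCc1ccccc1 | intermediate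
13 | (R,E)-2-[(S)-(4-benzyloxy-3,5-dimethoxyphenyl)(tert-butyldimethylsilyloxy)methyl]-4-(4-benzyloxy-3-methoxyphenyl)but-3-en-1-ol | COc1cc(/C=C/[C@H](CO)[C@H](O[Si](C)(C)C(C)(C)C)c2cc(OC)c(OCc3ccccc3)c(OC)c2)ccc1OCc1ccccc1 | intermediate (key-step precursor)
14 | carbon monoxide | [C-]#[O+] | starting material
15 | O-diphenylphosphinite of alkenol 13 | COc1cc(/C=C/[C@H](COP(c2ccccc2)c2ccccc2)[C@H](O[Si](C)(C)C(C)(C)C)c2cc(OC)c(OCc3ccccc3)c(OC)c2)ccc1OCc1ccccc1 | intermediate (not isolated)
16 | (2R,3R)-2-(4-benzyloxy-3-methoxybenzyl)-3-[(S)-(4-benzyloxy-3,5-dimethoxyphenyl)(tert-butyldimethylsilyloxy)methyl]-4-hydroxybutanal | COc1cc(C[C@@H](C=O)[C@H](CO)[C@H](O[Si](C)(C)C(C)(C)C)c2cc(OC)c(OCc3ccccc3)c(OC)c2)ccc1OCc1ccccc1 | intermediate (not isolated)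
17 | (3R,4R)-3-(4-benzyloxy-3-methoxybenzyl)-4-[(S)-(4-benzyloxy-3,5-dimethoxyphenyl)(tert-butyldimethylsilyloxy)methyl]tetrahydrofuran-2-ol, anomeric mixture | COc1cc(C[C@H]2C(O)OC[C@@H]2[C@H](O[Si](C)(C)C(C)(C)C)c2cc(OC)c(OCc3ccccc3)c(OC)c2)ccc1OCc1ccccc1 | intermediate (key-step product)
18 | (2R,3R)-2-(4-benzyloxy-3-methoxybenzyl)-3-[(S)-(4-benzyloxy-3,5-dimethoxyphenyl)(tert-butyldimethylsilyloxy)methyl]butane-1,4-diol | COc1cc(C[C@@H](CO)[C@H](CO)[C@H](O[Si](C)(C)C(C)(C)C)c2cc(OC)c(OCc3ccccc3)c(OC)c2)ccc1OCc1ccccc1 | intermediate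
19 | alkoxytriphenylphosphonium salt of diol 18 (shown at the C2 hydroxyl; hydrazide counter-ion) | COc1cc(C[C@@H](CO[P+](c2ccccc2)(c2ccccc2)c2ccccc2)[C@H](CO)[C@H](O[Si](C)(C)C(C)(C)C)c2cc(OC)c(OCc3ccccc3)c(OC)c2)ccc1OCc1ccccc1.CC(C)OC(=O)[N-]NC(=O)OC(C)C | intermediate (not isolated)
20 | (3R,4R)-3-(4-benzyloxy-3-methoxybenzyl)-4-[(S)-(4-benzyloxy-3,5-dimethoxyphenyl)(tert-butyldimethylsilyloxy)methyl]tetrahydrofuran | COc1cc(C[C@H]2COC[C@@H]2[C@H](O[Si](C)(C)C(C)(C)C)c2cc(OC)c(OCc3ccccc3)c(OC)c2)ccc1OCc1ccccc1 | intermediate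
21 | 4-{[(3R,4R)-4-[(S)-(tert-butyldimethylsilyloxy)(4-hydroxy-3,5-dimethoxyphenyl)methyl]tetrahydrofuran-3-yl]methyl}-2-methoxyphenol | COc1cc(C[C@H]2COC[C@@H]2[C@H](O[Si](C)(C)C(C)(C)C)c2cc(OC)c(O)c(OC)c2)ccc1O | intermediate
22 | (S)-(4-hydroxy-3,5-dimethoxyphenyl)[(3R,4R)-4-(4-hydroxy-3-methoxybenzyl)tetrahydrofuran-3-yl]methanol | COc1cc(C[C@H]2COC[C@@H]2[C@H](O)c2cc(OC)c(O)c(OC)c2)ccc1O | target

**Step count**

Total steps: 12. Longest linear sequence: 11 steps (steps 1–3 and 5–12, from 1 to 22); step 4 is a one-step side branch.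

**Steps most likely to fail**

1. Step 8 (the proposed new method). The undirected catalyst pathway may place the formyl group on the benzylic carbon C7' or simply hydrogenate the alkene, or ligand exchange onto the hindered primary alcohol may be too slow to compete. The fallback uses known silicon-tethered radical chemistry, sets out from 13 and returns at 18. Alkenol 13 is silylated with (bromomethyl)chlorodimethylsilane and Et3N in CH2Cl2 to give the (bromomethyl)dimethylsilyl ether F1. Slow addition of Bu3SnH/AIBN in benzene at 80 °C generates the silylmethyl radical, which should close 6-exo-trig onto C3 (Nishiyama–Stork cyclisation) because this gives the benzylic radical at C7'. A chair transition state with both substituents equatorial should give the trans-4,5-disubstituted 2,2-dimethyl-1,2-oxasilinane F2. Tamao oxidation (H2O2, KF, KHCO3, THF/MeOH) of the C–Si bond turns the tether carbon into the C2 hydroxymethyl group and delivers diol 18, from which step 10 follows.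

2. Step 5. The aryl-conjugated dienolate may add slowly to the electron-rich aldehyde, react through its γ-carbon, or let the aldolate revert, with loss of syn selectivity. The fallback brings the aryl group in after the aldol, sets out from 5 and 9, and returns at 12. Oxazolidinone 5 is deprotonated with n-BuLi and acylated with crotonyl chloride to give (S)-4-benzyl-3-[(E)-but-2-enoyl]oxazolidin-2-one F3. Deconjugative enolisation with Bu2BOTf/Et3N gives the parent boron dienolate F4, a long-established α-selective syn-aldol donor. Its reaction with 9 should give the α-vinyl syn-aldol adduct F5, and TBSOTf/2,6-lutidine then gives the silyl ether F6. Cross-metathesis of F6 with commercial 4-benzyloxy-3-methoxystyrene (C=Cc1ccc(OCc2ccccc2)c(OC)c1; second-generation Hoveyda–Grubbs catalyst, CH2Cl2, 40 °C) should form the (E)-styrene and give 12. This fallback also makes steps 1–3 unnecessary.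

3. Step 7. Hydride may attack the ring carbonyl of the hindered imide and open the oxazolidinone, or the silyl group may migrate from O7 to O5 under the basic borohydride conditions. The fallback changes the order of events, sets out from 11 and returns at 13. The free β-hydroxy imide 11, whose reduction is hydroxyl-assisted and less hindered, is treated with LiBH4 to give the (1S,2R)-1,3-diol F7. TBSOTf (excess) with 2,6-lutidine gives the bis-silyl ether F8. HF·pyridine buffered with pyridine in THF at 0 °C should remove the primary silyl ether selectively and give 13.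

**Further compounds**

F1 | step 8 | {[(R,E)-2-[(S)-(4-benzyloxy-3,5-dimethoxyphenyl)(tert-butyldimethylsilyloxy)methyl]-4-(4-benzyloxy-3-methoxyphenyl)but-3-en-1-yl]oxy}(bromomethyl)dimethylsilane | COc1cc(/C=C/[C@H](CO[Si](C)(C)CBr)[C@H](O[Si](C)(C)C(C)(C)C)c2cc(OC)c(OCc3ccccc3)c(OC)c2)ccc1OCc1ccccc1
F2 | step 8 | (4R,5R)-4-(4-benzyloxy-3-methoxybenzyl)-5-[(S)-(4-benzyloxy-3,5-dimethoxyphenyl)(tert-butyldimethylsilyloxy)methyl]-2,2-dimethyl-1,2-oxasilinane | COc1cc(C[C@H]2C[Si](C)(C)OC[C@@H]2[C@H](O[Si](C)(C)C(C)(C)C)c2cc(OC)c(OCc3ccccc3)c(OC)c2)ccc1OCc1ccccc1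
F3 | step 5 | (S)-4-benzyl-3-[(E)-but-2-enoyl]oxazolidin-2-one | C/C=C/C(=O)N1C(=O)OC[C@@H]1Cc1ccccc1
F4 | step 5 | dibutylboron (Z)-dienolate of F3 | C=C/C=C(\OB(CCCC)CCCC)N1C(=O)OC[C@@H]1Cc1ccccc1
F5 | step 5 | (S)-4-benzyl-3-[(S)-2-[(S)-(4-benzyloxy-3,5-dimethoxyphenyl)(hydroxy)methyl]but-3-enoyl]oxazolidin-2-one | C=C[C@H](C(=O)N1C(=O)OC[C@@H]1Cc1ccccc1)[C@H](O)c1cc(OC)c(OCc2ccccc2)c(OC)c1
F6 | step 5 | tert-butyldimethylsilyl ether of F5 | C=C[C@H](C(=O)N1C(=O)OC[C@@H]1Cc1ccccc1)[C@H](O[Si](C)(C)C(C)(C)C)c1cc(OC)c(OCc2ccccc2)c(OC)c1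
F7 | step 7 | (1S,2R)-1-(4-benzyloxy-3,5-dimethoxyphenyl)-2-[(E)-2-(4-benzyloxy-3-methoxyphenyl)ethenyl]propane-1,3-diol | COc1cc(/C=C/[C@H](CO)[C@H](O)c2cc(OC)c(OCc3ccccc3)c(OC)c2)ccc1OCc1ccccc1
F8 | step 7 | bis(tert-butyldimethylsilyl) ether of F7 | COc1cc(/C=C/[C@H](CO[Si](C)(C)C(C)(C)C)[C@H](O[Si](C)(C)C(C)(C)C)c2cc(OC)c(OCc3ccccc3)c(OC)c2)ccc1OCc1ccccc1
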